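## Retrosynthetic overview

1. The target is traced back to its fully aromatic tetradepside. The ring A para-quinol (the only stereocentre) is made in the last step by catalytic enantioselective para-hydroxylative dearomatisation of the ring A 4-hydroxybenzoate; this is done on the ester because the free quinol acid would decarboxylate to a hydroquinone.
2. The aromatic tetradepside is cut at the ester between rings B and C into a rings A–B acid and a rings C–D phenol, each made by one esterification.
3. Allyl ethers are the only protecting groups; the carboxyls of rings B and D travel as aldehydes and are unveiled by Pinnick oxidation.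
4. Rings A and C come from methyl 2,4-dihydroxy-3,6-dimethylbenzoate; rings B and D come from 4,5-dimethylresorcinol through one Vilsmeier aldehyde.
5. No ring is constructed: all four six-membered rings are bought as benzene rings. Joining order is A+B, C+D, AB+CD, then ring A is dearomatised.

Assumption: 4,5-dimethylresorcinol and methyl 2,4-dihydroxy-3,6-dimethylbenzoate (methyl atrarate, a bulk fragrance chemical) are taken as catalogue materials.

Assumption: the enantiomer of the iodoarene catalyst in step 14 is chosen to deliver the (R)-quinol; its sense of induction on this substrate is unknown, so a test run decides.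

## Route

Step 1
Reactants: 1 4,5-dimethylresorcinol
Product: 3 2,4-dihydroxy-5,6-dimethylbenzaldehyde, via aryl iminium chloride 2 (not isolated)
Conditions: POCl3 (1.2 eq), DMF (3 eq), MeCN, 0 °C → rt; then H2O, 50 °C
Reagents that add atoms: N,N-dimethylformamide, CN(C)C=O; water, O
Why: Vilsmeier–Haack formylation goes to C6 (para to one hydroxyl, ortho to the other), as orcinol gives orcylaldehyde, and not to the crowded C2 between the two hydroxyls; the iminium salt is hydrolysed on work-up.

Step 2
Reactants: 3 2,4-dihydroxy-5,6-dimethylbenzaldehyde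
Product: 4 3-chloro-2,4-dihydroxy-5,6-dimethylbenzaldehyde
Conditions: SO2Cl2 (1.0 eq), Et2O, 0 °C → rt
Reagents that add atoms: sulfuryl chloride, O=S(=O)(Cl)Cl
Why: Electrophilic aromatic chlorination can only occur at C3, the single unsubstituted ring carbon, which is activated by both flanking hydroxyls.

Step 3
Reactants: 5 methyl 2,4-dihydroxy-3,6-dimethylbenzoate
Product: 7 methyl 4-(allyloxy)-2-methoxy-3,6-dimethylbenzoate, via 4-O-allyl ether 6 (not isolated)
Conditions: allyl bromide (1.05 eq), K2CO3, DMF, rt; then MeI (4 eq), 50 °C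
Reagents that add atoms: allyl bromide, C=CCBr; iodomethane, CI
Why: Sequential Williamson etherification works because the unchelated 4-OH is alkylated at room temperature while the 2-OH, hydrogen-bonded to the ester, only reacts with excess MeI on warming.

Step 4
Reactants: 7 methyl 4-(allyloxy)-2-methoxy-3,6-dimethylbenzoate
Product: 8 4-(allyloxy)-2-methoxy-3,6-dimethylbenzoic acid
Conditions: KOH (5 eq), DMSO/H2O 4:1, 90 °C; then 1 M HCl
Reagents that add atoms: potassium hydroxide, [K+].[OH-]
Why: Saponification of the di-ortho-substituted benzoate needs hot hydroxide in aqueous DMSO, conditions under which the allyl and methyl aryl ethers are inert.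

Step 5
Reactants: 8 4-(allyloxy)-2-methoxy-3,6-dimethylbenzoic acid; 4 3-chloro-2,4-dihydroxy-5,6-dimethylbenzaldehyde
Product: 9 2-chloro-4-formyl-3-hydroxy-5,6-dimethylphenyl 4-(allyloxy)-2-methoxy-3,6-dimethylbenzoate (rings A–B aldehyde)
Conditions: TFAA (1.5 eq), toluene, 0 °C → rt
Reagents that add atoms: none
Why: Trifluoroacetic-anhydride-mediated depside esterification: the mixed anhydride of the electron-rich 2,6-disubstituted acid ionises to an acylium ion that acylates even a hindered phenol, and only the 4-OH reacts because the 2-OH is chelated to the formyl group.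

Step 6
Reactants: 9 rings A–B aldehyde
Product: 10 4-{[4-(allyloxy)-2-methoxy-3,6-dimethylbenzoyl]oxy}-3-chloro-2-hydroxy-5,6-dimethylbenzoic acid (rings A–B acid)
Conditions: NaClO2 (3 eq), NaH2PO4 (3 eq), 2-methyl-2-butene (20 eq), t-BuOH/THF/H2O, 0 °C → rt
Reagents that add atoms: sodium chlorite, [Na+].[O-]Cl=O
Why: Pinnick oxidation turns the aldehyde into the acid at about pH 4, where the aryl ester survives, and the excess trisubstituted alkene traps hypochlorous acid before it can touch the allyl ether or the rings.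

Step 7
Reactants: 5 methyl 2,4-dihydroxy-3,6-dimethylbenzoate
Product: 12 2,4-bis(allyloxy)-3,6-dimethylbenzoic acid, via bis-allyl methyl ester 11 (not isolated)
Conditions: allyl bromide (3 eq), K2CO3 (4 eq), DMSO, 60 °C; then aq. KOH, 90 °C; then 1 M HCl
Reagents that add atoms: allyl bromide, C=CCBr; potassium hydroxide, [K+].[OH-]
Why: Exhaustive Williamson allylation followed by saponification in the same pot needs no selectivity, and surplus allyl bromide is destroyed by the hydroxide.

Step 8
Reactants: 12 2,4-bis(allyloxy)-3,6-dimethylbenzoic acid; 3 2,4-dihydroxy-5,6-dimethylbenzaldehyde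
Product: 13 4-formyl-5-hydroxy-2,3-dimethylphenyl 2,4-bis(allyloxy)-3,6-dimethylbenzoate (rings C–D aldehyde)
Conditions: TFAA (1.5 eq), toluene, 0 °C → rt
Reagents that add atoms: none
Why: Trifluoroacetic-anhydride-mediated esterification as in step 5 acylates only the unchelated 4-OH of 3, and acid 12 has no free hydroxyl with which to self-condense.

Step 9
Reactants: 13 rings C–D aldehyde
Product: 14 4-formyl-5-methoxy-2,3-dimethylphenyl 2,4-bis(allyloxy)-3,6-dimethylbenzoate
Conditions: MeI (3 eq), K2CO3, DMF, rt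
Reagents that add atoms: iodomethane, CI
Why: Williamson methylation hits the only free phenol, so the 2-OMe of ring D is set without ever protecting its 4-OH (the ring C acyl group does that job), and the hindered aryl ester tolerates anhydrous carbonate.

Step 10
Reactants: 14 4-formyl-5-methoxy-2,3-dimethylphenyl 2,4-bis(allyloxy)-3,6-dimethylbenzoate
Product: 15 4-formyl-5-methoxy-2,3-dimethylphenyl 2,4-dihydroxy-3,6-dimethylbenzoate (rings C–D phenol)
Conditions: Pd(PPh3)4 (5 mol %), p-toluenesulfinic acid (2.5 eq), CH2Cl2, rt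
Reagents that add atoms: none
Why: Tsuji–Trost-type deallylation: zerovalent palladium ionises both allyl aryl ethers to π-allyl complexes that the sulfinate captures irreversibly, leaving aldehyde and aryl ester untouched.

Step 11
Reactants: 10 rings A–B acid; 15 rings C–D phenol
Product: 16 rings A–B–C–D aldehyde (ring A 4-O-allyl; ring D CHO)
Conditions: DCC (1.2 eq), toluene/CH2Cl2, 0 °C → rt
Reagents that add atoms: none
Why: Carbodiimide depside coupling of an ortho-hydroxybenzoic acid with a phenol is regioselective here because the 4-OH of ring C is the only unchelated hydroxyl present (the 2-OH groups of rings B and C are hydrogen-bonded to their ortho carbonyls).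

Step 12
Reactants: 16 rings A–B–C–D aldehyde
Product: 17 rings A–B–C–D acid (ring A 4-O-allyl; ring D CO2H)
Conditions: NaClO2 (3 eq), NaH2PO4 (3 eq), 2-methyl-2-butene (30 eq), t-BuOH/THF/H2O, rt
Reagents that add atoms: sodium chlorite, [Na+].[O-]Cl=O
Why: Pinnick oxidation unveils the ring D carboxyl from its aldehyde surrogate under buffered conditions that leave the three depside esters, the chelated phenols and the allyl ether alone.

Step 13
Reactants: 17 rings A–B–C–D acid
Product: 18 aromatic tetradepside (ring A 4-OH free; ring D CO2H)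
Conditions: Pd(PPh3)4 (5 mol %), p-toluenesulfinic acid (1.3 eq), CH2Cl2/THF, rt
Reagents that add atoms: none
Why: Palladium-catalysed allyl transfer to sulfinate frees the ring A phenol under neutral conditions, and zerovalent palladium with PPh3 does not insert into the aryl chloride at room temperature.

Step 14
Reactants: 18 aromatic tetradepside
Product: 19 target (R)-quinol CNP0248758.1
Conditions: C2-symmetric 2,2'-[(2-iodo-1,3-phenylene)bis(oxy)]bis(N-mesitylpropanamide) (15 mol %, whichever enantiomer leads to the (R)-quinol), mCPBA (1.2 eq), H2O (20 eq), CH2Cl2/(CF3)2CHOH 4:1, −20 °C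
Reagents that add atoms: water, O
Why: Proposed new method: mCPBA oxidises the chiral iodoarene to a trivalent iodine species that exchanges a ligand for the ring A phenol (the only phenol of 18 not locked in a hydrogen bond to an ortho carbonyl, and the most electron-rich), the folded lactamide arms distinguish the C3-methyl flank from the C5-H flank of the bound ring and cover one face, and water then adds SN2′-like to the para carbon C1 (ipso to the ester, as in the oxidative ipso-substitution of 4-hydroxybenzoic acids) from the open face as the iodoarene leaves, which sets the (R) quaternary carbinol and breaks the aromaticity of ring A; the closest known reaction type is the chiral aryl iodide/mCPBA-catalysed hydroxylative dearomatisation of para-substituted phenols to para-quinols, which is expected to give only moderate enantioselectivity and is unproven for an ester-bearing para carbon.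

## Compound list

1 | 4,5-dimethylresorcinol (4,5-dimethylbenzene-1,3-diol) | Cc1cc(O)cc(O)c1C | starting material
2 | (2,4-dihydroxy-5,6-dimethylbenzylidene)dimethyliminium chloride | C[N+](C)=Cc1c(O)cc(O)c(C)c1C.[Cl-] | intermediate
3 | 2,4-dihydroxy-5,6-dimethylbenzaldehyde | O=Cc1c(O)cc(O)c(C)c1C | intermediate
4 | 3-chloro-2,4-dihydroxy-5,6-dimethylbenzaldehyde | O=Cc1c(O)c(Cl)c(O)c(C)c1C | intermediate
5 | methyl 2,4-dihydroxy-3,6-dimethylbenzoate | COC(=O)c1c(C)cc(O)c(C)c1O | starting material
6 | methyl 4-(allyloxy)-2-hydroxy-3,6-dimethylbenzoate | COC(=O)c1c(C)cc(OCC=C)c(C)c1O | intermediate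
7 | methyl 4-(allyloxy)-2-methoxy-3,6-dimethylbenzoate | COC(=O)c1c(C)cc(OCC=C)c(C)c1OC | intermediate
8 | 4-(allyloxy)-2-methoxy-3,6-dimethylbenzoic acid | OC(=O)c1c(C)cc(OCC=C)c(C)c1OC | intermediate
9 | 2-chloro-4-formyl-3-hydroxy-5,6-dimethylphenyl 4-(allyloxy)-2-methoxy-3,6-dimethylbenzoate | O=Cc1c(O)c(Cl)c(OC(=O)c2c(C)cc(OCC=C)c(C)c2OC)c(C)c1C | intermediate
10 | 4-{[4-(allyloxy)-2-methoxy-3,6-dimethylbenzoyl]oxy}-3-chloro-2-hydroxy-5,6-dimethylbenzoic acid | OC(=O)c1c(O)c(Cl)c(OC(=O)c2c(C)cc(OCC=C)c(C)c2OC)c(C)c1C | intermediate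
11 | methyl 2,4-bis(allyloxy)-3,6-dimethylbenzoate | COC(=O)c1c(C)cc(OCC=C)c(C)c1OCC=C | intermediate
12 | 2,4-bis(allyloxy)-3,6-dimethylbenzoic acid | OC(=O)c1c(C)cc(OCC=C)c(C)c1OCC=C | intermediate
13 | 4-formyl-5-hydroxy-2,3-dimethylphenyl 2,4-bis(allyloxy)-3,6-dimethylbenzoate | O=Cc1c(O)cc(OC(=O)c2c(C)cc(OCC=C)c(C)c2OCC=C)c(C)c1C | intermediate
14 | 4-formyl-5-methoxy-2,3-dimethylphenyl 2,4-bis(allyloxy)-3,6-dimethylbenzoate | O=Cc1c(OC)cc(OC(=O)c2c(C)cc(OCC=C)c(C)c2OCC=C)c(C)c1C | intermediate
15 | 4-formyl-5-methoxy-2,3-dimethylphenyl 2,4-dihydroxy-3,6-dimethylbenzoate | O=Cc1c(OC)cc(OC(=O)c2c(C)cc(O)c(C)c2O)c(C)c1C | intermediate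
16 | 4-[(4-formyl-5-methoxy-2,3-dimethylphenoxy)carbonyl]-3-hydroxy-2,5-dimethylphenyl 4-{[4-(allyloxy)-2-methoxy-3,6-dimethylbenzoyl]oxy}-3-chloro-2-hydroxy-5,6-dimethylbenzoate | O=Cc1c(OC)cc(OC(=O)c2c(C)cc(OC(=O)c3c(O)c(Cl)c(OC(=O)c4c(C)cc(OCC=C)c(C)c4OC)c(C)c3C)c(C)c2O)c(C)c1C | intermediate
17 | 4-{[4-({4-[(4-(allyloxy)-2-methoxy-3,6-dimethylbenzoyl)oxy]-3-chloro-2-hydroxy-5,6-dimethylbenzoyl}oxy)-2-hydroxy-3,6-dimethylbenzoyl]oxy}-2-methoxy-5,6-dimethylbenzoic acid | OC(=O)c1c(OC)cc(OC(=O)c2c(C)cc(OC(=O)c3c(O)c(Cl)c(OC(=O)c4c(C)cc(OCC=C)c(C)c4OC)c(C)c3C)c(C)c2O)c(C)c1C | intermediate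
18 | 4-{[4-({3-chloro-2-hydroxy-4-[(4-hydroxy-2-methoxy-3,6-dimethylbenzoyl)oxy]-5,6-dimethylbenzoyl}oxy)-2-hydroxy-3,6-dimethylbenzoyl]oxy}-2-methoxy-5,6-dimethylbenzoic acid | OC(=O)c1c(OC)cc(OC(=O)c2c(C)cc(OC(=O)c3c(O)c(Cl)c(OC(=O)c4c(C)cc(O)c(C)c4OC)c(C)c3C)c(C)c2O)c(C)c1C | intermediate
19 | 4-{[4-({3-chloro-2-hydroxy-4-[({(1R)-1-hydroxy-2-methoxy-3,6-dimethyl-4-oxocyclohexa-2,5-dien-1-yl}carbonyl)oxy]-5,6-dimethylbenzoyl}oxy)-2-hydroxy-3,6-dimethylbenzoyl]oxy}-2-methoxy-5,6-dimethylbenzoic acid | COC1=C(C)C(=O)C=C(C)[C@]1(O)C(=O)Oc1c(C)c(C)c(C(=O)Oc2cc(C)c(C(=O)Oc3cc(OC)c(C(=O)O)c(C)c3C)c(O)c2C)c(O)c1Cl | target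

## Step count and risks

Total steps: 14. Longest linear sequence: 8 steps (for example steps 1, 8, 9, 10, 11, 12, 13, 14).

The three steps most likely to fail are 14, 11 and 5.

**Step 14 (enantioselective dearomatisation).** Water may attack an ortho carbon instead of the ester-bearing para carbon, or the enantioselectivity may be low. The fallback sets out from 18 and replaces the trivalent-iodine route by electrophilic oxygenation of the ring A phenolate followed by resolution. Photo-oxygenation (O2, tetraphenylporphyrin, visible light, NaHCO3, MeCN/H2O, 0 °C) adds singlet oxygen across C1/C4 of ring A and gives the racemic ring A 1-hydroperoxy-4-oxocyclohexa-2,5-diene tetradepside F1. Me2S in the same pot reduces it to the racemic quinol tetradepside F2. Preparative chiral SFC then separates the enantiomers, and the route is rejoined at 19.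

**Step 11 (union of the rings A–B acid with the rings C–D phenol).** The 4-aroyloxy salicylic acid 10 may activate poorly with DCC. The fallback changes the order of assembly to a linear one that uses a 4-alkoxy-2-hydroxy acid of the type proven in depside couplings. It sets out from 4, which is allylated at the unchelated 4-OH (allyl bromide, KHCO3, DMF) to 4-(allyloxy)-3-chloro-2-hydroxy-5,6-dimethylbenzaldehyde F3. Pinnick oxidation gives 4-(allyloxy)-3-chloro-2-hydroxy-5,6-dimethylbenzoic acid F4. This is coupled with 15 (DCC, or TFAA in toluene) to the rings B–C–D aldehyde with ring B as allyl ether F5. Deallylation (Pd(PPh3)4, p-toluenesulfinic acid) gives the rings B–C–D aldehyde with ring B 4-OH free F6. Acid 8 is then esterified onto that 4-OH with TFAA, and the route is rejoined at 16.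

**Step 5 (esterification of the phenol flanked by chlorine and methyl).** If the hindered, electron-poor 4-OH of 4 does not acylate, the ester is made before the chlorine is introduced. The fallback sets out from 3 and 8, which are joined with TFAA in toluene (the same reaction as step 8) to 4-formyl-5-hydroxy-2,3-dimethylphenyl 4-(allyloxy)-2-methoxy-3,6-dimethylbenzoate F7. Ring B is then chlorinated at its only free carbon by phenol-directed ortho-chlorination (NCS, catalytic diisopropylammonium chloride, toluene, rt). Ring A has no free hydroxyl to direct the reagent, so it should be left alone, and the route is rejoined at 9.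

## Further compounds

F1 | step 14 | racemic 4-{[4-({3-chloro-4-[({1-hydroperoxy-2-methoxy-3,6-dimethyl-4-oxocyclohexa-2,5-dien-1-yl}carbonyl)oxy]-2-hydroxy-5,6-dimethylbenzoyl}oxy)-2-hydroxy-3,6-dimethylbenzoyl]oxy}-2-methoxy-5,6-dimethylbenzoic acid | COC1=C(C)C(=O)C=C(C)C1(OO)C(=O)Oc1c(C)c(C)c(C(=O)Oc2cc(C)c(C(=O)Oc3cc(OC)c(C(=O)O)c(C)c3C)c(O)c2C)c(O)c1Cl
F2 | step 14 | racemic 19 | COC1=C(C)C(=O)C=C(C)C1(O)C(=O)Oc1c(C)c(C)c(C(=O)Oc2cc(C)c(C(=O)Oc3cc(OC)c(C(=O)O)c(C)c3C)c(O)c2C)c(O)c1Cl
F3 | step 11 | 4-(allyloxy)-3-chloro-2-hydroxy-5,6-dimethylbenzaldehyde | O=Cc1c(O)c(Cl)c(OCC=C)c(C)c1C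
F4 | step 11 | 4-(allyloxy)-3-chloro-2-hydroxy-5,6-dimethylbenzoic acid | OC(=O)c1c(O)c(Cl)c(OCC=C)c(C)c1C
F5 | step 11 | 4-[(4-formyl-5-methoxy-2,3-dimethylphenoxy)carbonyl]-3-hydroxy-2,5-dimethylphenyl 4-(allyloxy)-3-chloro-2-hydroxy-5,6-dimethylbenzoate | O=Cc1c(OC)cc(OC(=O)c2c(C)cc(OC(=O)c3c(O)c(Cl)c(OCC=C)c(C)c3C)c(C)c2O)c(C)c1C
F6 | step 11 | 4-[(4-formyl-5-methoxy-2,3-dimethylphenoxy)carbonyl]-3-hydroxy-2,5-dimethylphenyl 3-chloro-2,4-dihydroxy-5,6-dimethylbenzoate | O=Cc1c(OC)cc(OC(=O)c2c(C)cc(OC(=O)c3c(O)c(Cl)c(O)c(C)c3C)c(C)c2O)c(C)c1C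
F7 | step 5 | 4-formyl-5-hydroxy-2,3-dimethylphenyl 4-(allyloxy)-2-methoxy-3,6-dimethylbenzoate | O=Cc1c(O)cc(OC(=O)c2c(C)cc(OCC=C)c(C)c2OC)c(C)c1C
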